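## Analysis of the target

The target 28 has three aromatic rings: a guaiacyl ring A that carries an arylglycerol chain, a syringyl ring B whose phenolic oxygen forms the β-aryl ether of that chain, and ring C, which is fused to a 2,3-dihydrofuran and bears a 7-methoxy and a 5-formyl group. Its four stereocentres form two pairs that ring B keeps apart. C2 and C3 of the dihydrobenzofuran are trans (2R,3S); chain C1 and chain C2 of the propane unit are (1S,2R), the erythro (anti) arrangement. Neither pair can steer the other. The sensitive functions are the aryl aldehyde, the free ring A phenol para to a benzylic carbinol (quinone methide formation), the benzylic aryl ether bond O1–C2 (hydrogenolysis, Lewis acids), and C3, which can be epimerised only while it carries a carbonyl group. The synthesis is hard because both pairs need absolute control, because the doubly ortho-substituted oxygen of ring B must be joined to a secondary carbon, and because the oxygen functions sit at three oxidation levels. The strategy rests on the C2–C3 bond: it joins the two ring stereocentres, and C2 is a benzylic ether carbon between O1 and the electron-rich ring B, so its C–H bond lies five atoms from a carbenoid carbon placed at the future C3 on ring C.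

## Retrosynthetic reasoning

**28 back to 25.** The last operations only unmask. Three silyl ethers are removed from 27. The aldehyde of 27 comes from the benzylic alcohol of diol 26, which is told apart from the saturated primary alcohol at C3 by a benzylic-selective oxidant. Both alcohols of 26 come from the two methyl esters of 25. C5 therefore stays an ester for as long as base and hydride chemistry is in use, and the ring A benzylic oxygen is silylated before the oxidation so that only one benzylic alcohol is free.

**25 back to 23.** The chain C1–H bond is cut, leading through alcohol 24 to the α-aryloxy ketone 23. The forward step is a hydride reduction under chelate control between the ketone and the ether oxygen. It sets chain C1 relative to chain C2 and gives the erythro isomer.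

**23 to 14 + 22.** The bond between chain C2 and the ring B oxygen is cut. This is the only C–O bond of the chain at which a doubly ortho-substituted phenol can realistically be introduced, because a carbon next to a carbonyl group accepts weak, hindered nucleophiles with clean inversion. The cut is convergent: phenol 14 holds the whole dihydrobenzofuran and α-hydroxy ketone 22 holds ring A and the chain. The forward reaction must invert chain C2 (2S to 2R) without enolising the ketone.

**22 back to 15 and 17.** The primary silyl ether and the acetal are removed (21, 20), then the aryl–carbonyl bond is cut. That gives aryllithium 19, made from bromide 16 (from 15), and Weinreb amide 18 (from the chiral-pool ester 17). Chain C2 is bought, not made.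

**14 back to 12.** Phenol 14 comes from benzyl ether 13 by hydrogenolysis, done before any aldehyde exists. Trans diester 13 comes from the cis diester 12 by equilibration at C3, the only centre with an acidic hydrogen.

**12 to 11 (key disconnection).** The C2–C3 bond is cut. The precursor 11 is achiral: ring C carries a diazoacetate at the future C3 and ring B hangs on the ortho oxygen as a benzyl ether. One catalytic event forms the bond, the ring and both stereocentres. The catalyst is chosen among the chiral dirhodium tetracarboxylates with N-phthaloyl amino acid ligands, not the arylsulfonylprolinates: the latter are at their best with methine sites, whereas the former combine cis selectivity with discrimination of the two hydrogens of an O–CH2–aryl group.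

**11 back to 1, 3 and 8.** Diazo transfer leads to arylacetate 10. Its aryl–CH2 bond is cut to aryl iodide 7 and zinc enolate 9 (from 8), which gives the arylacetate in one step at the right oxidation level. The ether bond of 7 is cut to phenol 2 and benzylic bromide 6. Phenol 2 is the ortho-iodination product of 1, and 6 comes from 3 by benzylation (4), reduction (5) and bromination.

## Alternatives that were turned down

**Alternative 1:** Both aryl–oxygen bonds of ring C (O1–C7a and C7–O) are disconnected. Ring C enters as a 2-fluorophenyl group in the open-chain alcohol A2, which already contains C2 and C3 in their final configuration. In the forward step a hindered lithium amide removes the proton next to fluorine and fluoride leaves to give the C7–C7a aryne. The benzylic alkoxide adds to C7a, closing the ring without touching a stereocentre. The aryl anion left at C7 is trapped with a borate ester and oxidised to phenol A1.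
- For it: one fluorine atom delivers both ring C oxygens with defined regiochemistry. The trans relationship is fixed before cyclisation and needs no epimerisation. C5 is already an acetal at the aldehyde level, so no ester reduction and reoxidation are needed. On these last two points it is stronger than the chosen route.
- Against it: the ring closure creates no stereocentre, so A2 must first be made as a single anti isomer by a separate asymmetric C–C bond formation between two aryl-bearing carbons. The strongly basic medium meets a doubly activated benzylic C–H at the future C3 and a β-silyloxy group, so elimination threatens. The amide base can add to the aryne, and the aryl anion must survive proton sources until it is trapped. Methylation of O7 and removal of acetal, methoxymethyl and silyl groups then use up most of the steps saved.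
- Comparison: in place of the better oxidation-state economy, the chosen strategy makes both ring stereocentres in one catalytic step under neutral conditions from an achiral precursor that is reached in a few steps.

**Alternative 2:** Only O1–C2 is disconnected. The precursor is the 2,3-diarylpropyl acetate A4, whose single stereocentre (the future C3) would come from one catalytic asymmetric step. In the forward step a mild silver oxidant converts the syringyl phenol of A4 into its para-quinone methide, and the ring C phenol adds to the exocyclic carbon in a 5-exo-trig closure that favours trans A3.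
- For it: the closure follows the intrinsic trans preference of such additions. A3 already has the ring B phenol free, the aldehyde in place and C3 at the alcohol level, so debenzylation, epimerisation and the reduction/reoxidation pair all disappear. In step economy after ring closure it is clearly stronger.
- Against it: C2 is not set by a reagent but relayed from C3 through a planar intermediate, so the cis isomer can be minimised but not excluded. The quinone methide has a hydrogen on the adjacent carbon, and tautomerisation to the conjugated alkene would erase the only stereocentre. An electron-rich phenol has to be oxidised next to an aldehyde and a second phenol. A4 still needs its own enantioselective synthesis.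
- Comparison: the chosen strategy sets C2 directly by the catalyst with every phenol capped, and pays for this with three to four extra functional-group steps.

**Alternative 3:** C3–C3a and O1–C2 are disconnected in one late step between the iodophenol A6 and the styrene A7, which already carries the complete erythro side chain. In the forward step a palladium catalyst with a chiral phosphine inserts into the C–I bond of A6 and the alkene of A7 inserts into the aryl–palladium bond. The benzylic palladium species is captured by the neighbouring phenol oxygen while a silver salt removes iodide, giving the protected target A5.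
- For it: it is the most convergent plan. Two bonds and the ring form in one step from complete fragments, the aldehyde is present from the start, and only deprotection remains. In convergence and total count it is stronger.
- Against it: the absolute sense of this oxyarylation is not secured for electron-rich styrenes. The insertion sets C3, but the C–O bond forms from a benzylic palladium species that can ionise towards a cation stabilised by ring B, so the outcome depends on a ligand effect that is not established. The side-chain stereocentres are too remote to help, so failure would give a near-equal mixture of diastereomers of the most valuable intermediate. β-Hydride elimination to the Heck product competes. The final benzyl removal would have to spare an aldehyde and two benzylic C–O bonds.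
- Comparison: the chosen route places its one uncertain asymmetric step early, on cheap achiral material, and attaches the side chain afterwards by stereospecific chemistry. It concedes convergence.

Key step: step 8

Assumption: the sense of induction that Rh2(S-PTTL)4 (dirhodium tetrakis[N-phthaloyl-(S)-tert-leucinate]) shows with simpler aryl benzyl ethers (2R,3S cis product) is taken to hold for 11; if it proves opposite, Rh2(R-PTTL)4 is used and nothing else changes.

## Route

Step 1
Reactants: 1 methyl vanillate
Product: 2 methyl 4-hydroxy-3-iodo-5-methoxybenzoate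
Conditions: NIS, TFA (cat.), MeCN, rt
Reagents that add atoms: N-iodosuccinimide, O=C1CCC(=O)N1I
Why: Electrophilic aromatic iodination; the phenol directs to its only free ortho position, the para position being blocked by the ester.

Step 2
Reactants: 3 syringaldehyde
Product: 4 4-(benzyloxy)-3,5-dimethoxybenzaldehyde
Conditions: BnBr, K2CO3, DMF, 60 °C
Reagents that add atoms: benzyl bromide, BrCc1ccccc1
Why: Williamson O-benzylation of the hindered but acidic syringyl phenol; the aldehyde is inert to carbonate.

Step 3
Reactants: 4 4-(benzyloxy)-3,5-dimethoxybenzaldehyde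
Product: 5 [4-(benzyloxy)-3,5-dimethoxyphenyl]methanol
Conditions: NaBH4, MeOH, 0 °C
Reagents that add atoms: none
Why: Borohydride reduction of the aryl aldehyde to the benzylic alcohol; the ethers are untouched.

Step 4
Reactants: 5 [4-(benzyloxy)-3,5-dimethoxyphenyl]methanol
Product: 6 2-(benzyloxy)-5-(bromomethyl)-1,3-dimethoxybenzene
Conditions: PBr3, CH2Cl2, 0 °C
Reagents that add atoms: phosphorus tribromide, BrP(Br)Br
Why: Bromination of the benzylic alcohol through its phosphite ester; the electron-rich bromide ionises easily and is used at once.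

Step 5
Reactants: 2 methyl 4-hydroxy-3-iodo-5-methoxybenzoate; 6 2-(benzyloxy)-5-(bromomethyl)-1,3-dimethoxybenzene
Product: 7 methyl 4-{[4-(benzyloxy)-3,5-dimethoxyphenyl]methoxy}-3-iodo-5-methoxybenzoate
Conditions: K2CO3, DMF, rt
Reagents that add atoms: none
Why: Williamson etherification; the phenol of 2 is acidified by the para ester and the ortho iodine, and its phenoxide alkylates the reactive benzylic bromide although both ortho positions are occupied.

Step 6
Reactants: 7 methyl 4-{[4-(benzyloxy)-3,5-dimethoxyphenyl]methoxy}-3-iodo-5-methoxybenzoate; 8 methyl bromoacetate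
Product: 10 methyl 4-{[4-(benzyloxy)-3,5-dimethoxyphenyl]methoxy}-3-methoxy-5-(2-methoxy-2-oxoethyl)benzoate, via (2-methoxy-2-oxoethyl)zinc bromide 9 (not isolated)
Conditions: 8, Zn dust (TMSCl-activated), THF, rt; then 7, Pd2(dba)3 (cat.), XPhos (cat.), THF, 50 °C
Reagents that add atoms: none
Why: Negishi-type cross-coupling of a Reformatsky zinc enolate with the aryl iodide; the C-bound zinc enolate is not basic, so both esters and the benzylic ethers survive, and mono-arylation gives the arylacetate at the oxidation level needed for diazo transfer.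

Step 7
Reactants: 10 methyl 4-{[4-(benzyloxy)-3,5-dimethoxyphenyl]methoxy}-3-methoxy-5-(2-methoxy-2-oxoethyl)benzoate
Product: 11 methyl 2-diazo-2-[2-{[4-(benzyloxy)-3,5-dimethoxyphenyl]methoxy}-3-methoxy-5-(methoxycarbonyl)phenyl]acetate
Conditions: p-ABSA, DBU, MeCN, 0 °C → rt
Reagents that add atoms: 4-acetamidobenzenesulfonyl azide, CC(=O)Nc1ccc(cc1)S(=O)(=O)N=[N+]=[N-]
Why: Regitz diazo transfer; DBU deprotonates the benzylic ester position, the enolate attacks the sulfonyl azide, and loss of the sulfonamide leaves the donor–acceptor diazo ester.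

Step 8
Reactants: 11 methyl 2-diazo-2-[2-{[4-(benzyloxy)-3,5-dimethoxyphenyl]methoxy}-3-methoxy-5-(methoxycarbonyl)phenyl]acetate
Product: 12 dimethyl (2R,3S)-2-[4-(benzyloxy)-3,5-dimethoxyphenyl]-7-methoxy-2,3-dihydro-1-benzofuran-3,5-dicarboxylate (cis)
Conditions: Rh2(S-PTTL)4 (2 mol%), toluene, −78 → −40 °C, slow addition of 11 at high dilution
Reagents that add atoms: none
Why: The dirhodium carboxylate expels N2 from 11 and forms a donor–acceptor rhodium carbenoid at the future C3. The carbenoid carbon inserts into one C–H bond of the O–CH2 group five atoms away through a concerted, asynchronous three-centre transition state with hydride-transfer character; the closest known reaction type is the dirhodium tetracarboxylate-catalysed intramolecular C–H insertion of ortho-benzyloxy aryldiazoacetates to cis-2-aryl-2,3-dihydrobenzofuran-3-carboxylates. The dihydrofuran ring closes by this 1,5-insertion, through a five-membered cyclic transition state that forms the C2–C3 bond. C2 is set by the catalyst: the phthalimido wall of Rh2(S-PTTL)4 exposes one of the two enantiotopic benzylic hydrogens to the carbenoid, which should lead to 2R. C3 is set in the same event, and the kinetic product should be cis because aryl and ester end on the same face in the compact transition state; step 9 corrects this. Site selectivity rests on geometry and electronics: only the O–CH2 hydrogens of the syringyl benzyl ether can reach a five-membered transition state, and they are activated by the ether oxygen and the trialkoxyaryl ring, whereas the benzyl protecting group and the methyl ethers are remote. Low temperature, slow addition and dilution should hold back carbene dimerisation and attack on the π system of ring B.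

Step 9
Reactants: 12 dimethyl (2R,3S)-2-[4-(benzyloxy)-3,5-dimethoxyphenyl]-7-methoxy-2,3-dihydro-1-benzofuran-3,5-dicarboxylate
Product: 13 dimethyl (2R,3R)-2-[4-(benzyloxy)-3,5-dimethoxyphenyl]-7-methoxy-2,3-dihydro-1-benzofuran-3,5-dicarboxylate (trans)
Conditions: NaOMe, MeOH/THF, rt
Reagents that add atoms: none
Why: Epimerisation through the C3 ester enolate to the thermodynamically preferred trans isomer; C2 has no acidic hydrogen, and ring opening by β-elimination of the O1 phenoxide is the reverse of a 5-endo-trig closure (C2–O1 bond nearly orthogonal to the enolate π system), so the 2R centre should be kept.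

Step 10
Reactants: 13 dimethyl (2R,3R)-2-[4-(benzyloxy)-3,5-dimethoxyphenyl]-7-methoxy-2,3-dihydro-1-benzofuran-3,5-dicarboxylate
Product: 14 dimethyl (2R,3R)-2-(4-hydroxy-3,5-dimethoxyphenyl)-7-methoxy-2,3-dihydro-1-benzofuran-3,5-dicarboxylate
Conditions: H2 (1 atm), Pd/C, EtOAc, rt
Reagents that add atoms: none
Why: Hydrogenolysis of the primary benzyl aryl ether; the cyclic secondary benzylic C2–O1 bond is cleaved more slowly, and doing this before any aldehyde exists avoids carbonyl hydrogenation.

Step 11
Reactants: 15 4-bromo-2-methoxyphenol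
Product: 16 (4-bromo-2-methoxyphenoxy)tri(propan-2-yl)silane
Conditions: TIPSCl, imidazole, DMF, rt
Reagents that add atoms: chlorotriisopropylsilane, CC(C)[Si](Cl)(C(C)C)C(C)C
Why: Silylation of the phenol; the bulky aryl silyl ether tolerates n-BuLi, Mitsunobu conditions and hydride reagents and is removed by fluoride at the end.

Step 12
Reactants: 17 methyl (4S)-2,2-dimethyl-1,3-dioxolane-4-carboxylate
Product: 18 (4S)-N-methoxy-N,2,2-trimethyl-1,3-dioxolane-4-carboxamide
Conditions: MeNHOMe·HCl, iPrMgCl, THF, −20 → 0 °C
Reagents that add atoms: N,O-dimethylhydroxylamine hydrochloride, CNOC.Cl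
Why: Weinreb amide formation from the ester with the chloromagnesium amide made in the flask; this weakly basic amide leaves the α-alkoxy stereocentre intact.

Step 13
Reactants: 16 (4-bromo-2-methoxyphenoxy)tri(propan-2-yl)silane; 18 (4S)-N-methoxy-N,2,2-trimethyl-1,3-dioxolane-4-carboxamide
Product: 20 [(4S)-2,2-dimethyl-1,3-dioxolan-4-yl][3-methoxy-4-(triisopropylsilyloxy)phenyl]methanone, via [3-methoxy-4-(triisopropylsilyloxy)phenyl]lithium 19 (not isolated)
Conditions: 16, n-BuLi, THF, −78 °C; then 18, −78 → 0 °C; aq. NH4Cl
Reagents that add atoms: none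
Why: Bromine–lithium exchange gives the aryllithium, which adds once to the Weinreb amide; the chelated tetrahedral adduct collapses only on work-up, so no tertiary alcohol forms and the stereocentre never faces a free ketone under basic conditions.

Step 14
Reactants: 20 [(4S)-2,2-dimethyl-1,3-dioxolan-4-yl][3-methoxy-4-(triisopropylsilyloxy)phenyl]methanone
Product: 21 (2S)-2,3-dihydroxy-1-[3-methoxy-4-(triisopropylsilyloxy)phenyl]propan-1-one
Conditions: AcOH/H2O/THF (3:1:1), 40 °C
Reagents that add atoms: none
Why: Acid-catalysed hydrolysis of the isopropylidene acetal; mild aqueous acid keeps the aryl silyl ether and avoids the base-mediated enediol pathway that would racemise the α-hydroxy ketone.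

Step 15
Reactants: 21 (2S)-2,3-dihydroxy-1-[3-methoxy-4-(triisopropylsilyloxy)phenyl]propan-1-one
Product: 22 (2S)-3-(tert-butyldimethylsilyloxy)-2-hydroxy-1-[3-methoxy-4-(triisopropylsilyloxy)phenyl]propan-1-one
Conditions: TBSCl, imidazole, CH2Cl2, 0 °C
Reagents that add atoms: tert-butyldimethylsilyl chloride, CC(C)(C)[Si](C)(C)Cl
Why: Selective silylation of the primary hydroxyl; the secondary hydroxyl next to the carbonyl is more hindered and less nucleophilic and stays free for the coupling.

Step 16
Reactants: 14 dimethyl (2R,3R)-2-(4-hydroxy-3,5-dimethoxyphenyl)-7-methoxy-2,3-dihydro-1-benzofuran-3,5-dicarboxylate; 22 (2S)-3-(tert-butyldimethylsilyloxy)-2-hydroxy-1-[3-methoxy-4-(triisopropylsilyloxy)phenyl]propan-1-one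
Product: 23 dimethyl (2R,3R)-2-[4-({(2R)-3-(tert-butyldimethylsilyloxy)-1-[3-methoxy-4-(triisopropylsilyloxy)phenyl]-1-oxopropan-2-yl}oxy)-3,5-dimethoxyphenyl]-7-methoxy-2,3-dihydro-1-benzofuran-3,5-dicarboxylate
Conditions: PPh3, DIAD, toluene, 0 °C → rt
Reagents that add atoms: none
Why: Mitsunobu etherification; the phenol protonates the betaine, the secondary alcohol is activated as its alkoxyphosphonium ion and is displaced by the phenoxide in an SN2 step that the adjacent carbonyl accelerates, so the aryl ether should form with inversion (2S to 2R).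

Step 17
Reactants: 23 dimethyl (2R,3R)-2-[4-({(2R)-3-(tert-butyldimethylsilyloxy)-1-[3-methoxy-4-(triisopropylsilyloxy)phenyl]-1-oxopropan-2-yl}oxy)-3,5-dimethoxyphenyl]-7-methoxy-2,3-dihydro-1-benzofuran-3,5-dicarboxylate
Product: 24 dimethyl (2R,3R)-2-[4-({(1S,2R)-3-(tert-butyldimethylsilyloxy)-1-hydroxy-1-[3-methoxy-4-(triisopropylsilyloxy)phenyl]propan-2-yl}oxy)-3,5-dimethoxyphenyl]-7-methoxy-2,3-dihydro-1-benzofuran-3,5-dicarboxylate
Conditions: Zn(BH4)2, Et2O, −78 → −30 °C
Reagents that add atoms: none
Why: Chelation-controlled (Cram chelate) hydride reduction; zinc bridges the ketone oxygen and the α-aryloxy oxygen, assisted by an ortho-methoxy group of ring B, and hydride enters from the face opposite the CH2OTBS group, which should give the anti (erythro) 1S alcohol; the esters are not reduced at this temperature.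

Step 18
Reactants: 24 dimethyl (2R,3R)-2-[4-({(1S,2R)-3-(tert-butyldimethylsilyloxy)-1-hydroxy-1-[3-methoxy-4-(triisopropylsilyloxy)phenyl]propan-2-yl}oxy)-3,5-dimethoxyphenyl]-7-methoxy-2,3-dihydro-1-benzofuran-3,5-dicarboxylate
Product: 25 dimethyl (2R,3R)-2-[4-({(1S,2R)-1,3-bis(tert-butyldimethylsilyloxy)-1-[3-methoxy-4-(triisopropylsilyloxy)phenyl]propan-2-yl}oxy)-3,5-dimethoxyphenyl]-7-methoxy-2,3-dihydro-1-benzofuran-3,5-dicarboxylate
Conditions: TBSOTf, 2,6-lutidine, CH2Cl2, −78 → 0 °C
Reagents that add atoms: tert-butyldimethylsilyl trifluoromethanesulfonate, CC(C)(C)[Si](C)(C)OS(=O)(=O)C(F)(F)F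
Why: Silylation of the hindered secondary benzylic alcohol with the silyl triflate; this masks the only other benzylic alcohol before the oxidation in step 20.

Step 19
Reactants: 25 dimethyl (2R,3R)-2-[4-({(1S,2R)-1,3-bis(tert-butyldimethylsilyloxy)-1-[3-methoxy-4-(triisopropylsilyloxy)phenyl]propan-2-yl}oxy)-3,5-dimethoxyphenyl]-7-methoxy-2,3-dihydro-1-benzofuran-3,5-dicarboxylate
Product: 26 [(2R,3S)-2-[4-({(1S,2R)-1,3-bis(tert-butyldimethylsilyloxy)-1-[3-methoxy-4-(triisopropylsilyloxy)phenyl]propan-2-yl}oxy)-3,5-dimethoxyphenyl]-3-(hydroxymethyl)-7-methoxy-2,3-dihydro-1-benzofuran-5-yl]methanol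
Conditions: iBu2AlH, CH2Cl2, −78 → 0 °C; aq. potassium sodium tartrate
Reagents that add atoms: none
Why: Hydride reduction of both methyl esters to primary alcohols; the silyl ethers tolerate the reagent, and C3 is no longer epimerisable once it carries CH2OH (the descriptor changes to 3S by priority only).

Step 20
Reactants: 26 [(2R,3S)-2-[4-({(1S,2R)-1,3-bis(tert-butyldimethylsilyloxy)-1-[3-methoxy-4-(triisopropylsilyloxy)phenyl]propan-2-yl}oxy)-3,5-dimethoxyphenyl]-3-(hydroxymethyl)-7-methoxy-2,3-dihydro-1-benzofuran-5-yl]methanol
Product: 27 (2R,3S)-2-[4-({(1S,2R)-1,3-bis(tert-butyldimethylsilyloxy)-1-[3-methoxy-4-(triisopropylsilyloxy)phenyl]propan-2-yl}oxy)-3,5-dimethoxyphenyl]-3-(hydroxymethyl)-7-methoxy-2,3-dihydro-1-benzofuran-5-carbaldehyde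
Conditions: MnO2, CH2Cl2, rt
Reagents that add atoms: none
Why: MnO2 oxidises benzylic but not saturated primary alcohols, so only the ring C hydroxymethyl group should become the aldehyde; the ring A benzylic oxygen and the phenol are silylated and cannot react.

Step 21
Reactants: 27 (2R,3S)-2-[4-({(1S,2R)-1,3-bis(tert-butyldimethylsilyloxy)-1-[3-methoxy-4-(triisopropylsilyloxy)phenyl]propan-2-yl}oxy)-3,5-dimethoxyphenyl]-3-(hydroxymethyl)-7-methoxy-2,3-dihydro-1-benzofuran-5-carbaldehyde
Product: 28 (2R,3S)-2-[4-({(1S,2R)-1,3-dihydroxy-1-(4-hydroxy-3-methoxyphenyl)propan-2-yl}oxy)-3,5-dimethoxyphenyl]-3-(hydroxymethyl)-7-methoxy-2,3-dihydro-1-benzofuran-5-carbaldehyde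
Conditions: Bu4NF, AcOH, THF, 0 °C → rt
Reagents that add atoms: none
Why: Fluoride cleavage of the aryl silyl ether and both alkyl silyl ethers; acetic acid buffers the phenoxide and alkoxides, which protects the aldehyde and suppresses quinone methide chemistry at the freed 4-hydroxybenzylic position.

## Compound list

1 | methyl vanillate | COC(=O)c1ccc(O)c(OC)c1 | starting material
2 | methyl 4-hydroxy-3-iodo-5-methoxybenzoate | COC(=O)c1cc(I)c(O)c(OC)c1 | intermediate
3 | syringaldehyde | COc1cc(C=O)cc(OC)c1O | starting material
4 | 4-(benzyloxy)-3,5-dimethoxybenzaldehyde | COc1cc(C=O)cc(OC)c1OCc1ccccc1 | intermediate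
5 | [4-(benzyloxy)-3,5-dimethoxyphenyl]methanol | COc1cc(CO)cc(OC)c1OCc1ccccc1 | intermediate
6 | 2-(benzyloxy)-5-(bromomethyl)-1,3-dimethoxybenzene | COc1cc(CBr)cc(OC)c1OCc1ccccc1 | intermediate
7 | methyl 4-{[4-(benzyloxy)-3,5-dimethoxyphenyl]methoxy}-3-iodo-5-methoxybenzoate | COC(=O)c1cc(I)c(OCc2cc(OC)c(OCc3ccccc3)c(OC)c2)c(OC)c1 | intermediate
8 | methyl bromoacetate | COC(=O)CBr | starting material
9 | (2-methoxy-2-oxoethyl)zinc bromide | COC(=O)C[Zn]Br | intermediate
10 | methyl 4-{[4-(benzyloxy)-3,5-dimethoxyphenyl]methoxy}-3-methoxy-5-(2-methoxy-2-oxoethyl)benzoate | COC(=O)Cc1cc(C(=O)OC)cc(OC)c1OCc1cc(OC)c(OCc2ccccc2)c(OC)c1 | intermediate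
11 | methyl 2-diazo-2-[2-{[4-(benzyloxy)-3,5-dimethoxyphenyl]methoxy}-3-methoxy-5-(methoxycarbonyl)phenyl]acetate | COC(=O)C(=[N+]=[N-])c1cc(C(=O)OC)cc(OC)c1OCc1cc(OC)c(OCc2ccccc2)c(OC)c1 | intermediate
12 | dimethyl (2R,3S)-2-[4-(benzyloxy)-3,5-dimethoxyphenyl]-7-methoxy-2,3-dihydro-1-benzofuran-3,5-dicarboxylate (cis) | COc1cc(cc(OC)c1OCc1ccccc1)[C@@H]1Oc2c(OC)cc(C(=O)OC)cc2[C@@H]1C(=O)OC | intermediate
13 | dimethyl (2R,3R)-2-[4-(benzyloxy)-3,5-dimethoxyphenyl]-7-methoxy-2,3-dihydro-1-benzofuran-3,5-dicarboxylate (trans) | COc1cc(cc(OC)c1OCc1ccccc1)[C@@H]1Oc2c(OC)cc(C(=O)OC)cc2[C@H]1C(=O)OC | intermediate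
14 | dimethyl (2R,3R)-2-(4-hydroxy-3,5-dimethoxyphenyl)-7-methoxy-2,3-dihydro-1-benzofuran-3,5-dicarboxylate | COc1cc(cc(OC)c1O)[C@@H]1Oc2c(OC)cc(C(=O)OC)cc2[C@H]1C(=O)OC | intermediate
15 | 4-bromo-2-methoxyphenol | COc1cc(Br)ccc1O | starting material
16 | (4-bromo-2-methoxyphenoxy)tri(propan-2-yl)silane | COc1cc(Br)ccc1O[Si](C(C)C)(C(C)C)C(C)C | intermediate
17 | methyl (4S)-2,2-dimethyl-1,3-dioxolane-4-carboxylate | COC(=O)[C@@H]1COC(C)(C)O1 | starting material
18 | (4S)-N-methoxy-N,2,2-trimethyl-1,3-dioxolane-4-carboxamide | CON(C)C(=O)[C@@H]1COC(C)(C)O1 | intermediate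
19 | [3-methoxy-4-(triisopropylsilyloxy)phenyl]lithium | [Li]c1ccc(O[Si](C(C)C)(C(C)C)C(C)C)c(OC)c1 | intermediate
20 | [(4S)-2,2-dimethyl-1,3-dioxolan-4-yl][3-methoxy-4-(triisopropylsilyloxy)phenyl]methanone | COc1cc(ccc1O[Si](C(C)C)(C(C)C)C(C)C)C(=O)[C@@H]1COC(C)(C)O1 | intermediate
21 | (2S)-2,3-dihydroxy-1-[3-methoxy-4-(triisopropylsilyloxy)phenyl]propan-1-one | COc1cc(ccc1O[Si](C(C)C)(C(C)C)C(C)C)C(=O)[C@@H](O)CO | intermediate
22 | (2S)-3-(tert-butyldimethylsilyloxy)-2-hydroxy-1-[3-methoxy-4-(triisopropylsilyloxy)phenyl]propan-1-one | COc1cc(ccc1O[Si](C(C)C)(C(C)C)C(C)C)C(=O)[C@@H](O)CO[Si](C)(C)C(C)(C)C | intermediate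
23 | dimethyl (2R,3R)-2-[4-({(2R)-3-(tert-butyldimethylsilyloxy)-1-[3-methoxy-4-(triisopropylsilyloxy)phenyl]-1-oxopropan-2-yl}oxy)-3,5-dimethoxyphenyl]-7-methoxy-2,3-dihydro-1-benzofuran-3,5-dicarboxylate | COc1cc(C(=O)[C@@H](CO[Si](C)(C)C(C)(C)C)Oc2c(OC)cc([C@@H]3Oc4c(OC)cc(C(=O)OC)cc4[C@H]3C(=O)OC)cc2OC)ccc1O[Si](C(C)C)(C(C)C)C(C)C | intermediate
24 | dimethyl (2R,3R)-2-[4-({(1S,2R)-3-(tert-butyldimethylsilyloxy)-1-hydroxy-1-[3-methoxy-4-(triisopropylsilyloxy)phenyl]propan-2-yl}oxy)-3,5-dimethoxyphenyl]-7-methoxy-2,3-dihydro-1-benzofuran-3,5-dicarboxylate | COc1cc([C@H](O)[C@@H](CO[Si](C)(C)C(C)(C)C)Oc2c(OC)cc([C@@H]3Oc4c(OC)cc(C(=O)OC)cc4[C@H]3C(=O)OC)cc2OC)ccc1O[Si](C(C)C)(C(C)C)C(C)C | intermediate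
25 | dimethyl (2R,3R)-2-[4-({(1S,2R)-1,3-bis(tert-butyldimethylsilyloxy)-1-[3-methoxy-4-(triisopropylsilyloxy)phenyl]propan-2-yl}oxy)-3,5-dimethoxyphenyl]-7-methoxy-2,3-dihydro-1-benzofuran-3,5-dicarboxylate | COc1cc([C@H](O[Si](C)(C)C(C)(C)C)[C@@H](CO[Si](C)(C)C(C)(C)C)Oc2c(OC)cc([C@@H]3Oc4c(OC)cc(C(=O)OC)cc4[C@H]3C(=O)OC)cc2OC)ccc1O[Si](C(C)C)(C(C)C)C(C)C | intermediate
26 | [(2R,3S)-2-[4-({(1S,2R)-1,3-bis(tert-butyldimethylsilyloxy)-1-[3-methoxy-4-(triisopropylsilyloxy)phenyl]propan-2-yl}oxy)-3,5-dimethoxyphenyl]-3-(hydroxymethyl)-7-methoxy-2,3-dihydro-1-benzofuran-5-yl]methanol | COc1cc([C@H](O[Si](C)(C)C(C)(C)C)[C@@H](CO[Si](C)(C)C(C)(C)C)Oc2c(OC)cc([C@@H]3Oc4c(OC)cc(CO)cc4[C@H]3CO)cc2OC)ccc1O[Si](C(C)C)(C(C)C)C(C)C | intermediate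
27 | (2R,3S)-2-[4-({(1S,2R)-1,3-bis(tert-butyldimethylsilyloxy)-1-[3-methoxy-4-(triisopropylsilyloxy)phenyl]propan-2-yl}oxy)-3,5-dimethoxyphenyl]-3-(hydroxymethyl)-7-methoxy-2,3-dihydro-1-benzofuran-5-carbaldehyde | COc1cc([C@H](O[Si](C)(C)C(C)(C)C)[C@@H](CO[Si](C)(C)C(C)(C)C)Oc2c(OC)cc([C@@H]3Oc4c(OC)cc(C=O)cc4[C@H]3CO)cc2OC)ccc1O[Si](C(C)C)(C(C)C)C(C)C | intermediate
28 | (2R,3S)-2-[4-({(1S,2R)-1,3-dihydroxy-1-(4-hydroxy-3-methoxyphenyl)propan-2-yl}oxy)-3,5-dimethoxyphenyl]-3-(hydroxymethyl)-7-methoxy-2,3-dihydro-1-benzofuran-5-carbaldehyde | COc1cc([C@H](O)[C@@H](CO)Oc2c(OC)cc([C@@H]3Oc4c(OC)cc(C=O)cc4[C@H]3CO)cc2OC)ccc1O | target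

## Step count and least certain steps

Total step count: 21. Longest linear sequence: 15 steps (from 3 through steps 2–10 and 16–21). The branch from 1 joins at step 5, and the ring A fragment (steps 11–15) joins at step 16.

**Step 8 (key step).** The most likely failure is poor discrimination between the two enantiotopic benzylic hydrogens. The trioxygenated ring is bulky, and the neighbouring 3-methoxy group twists the O–CH2 bond out of the plane of ring C, so the catalyst pocket may not fit as it does for simpler ethers. Leakage to the trans isomer is harmless, since step 9 produces it anyway. Addition of the carbenoid to the electron-rich π system of ring B and carbene dimerisation are the chemical side paths. The fallback replaces catalyst control by auxiliary control. It sets out from 10 and returns at 13.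
- The aliphatic ester of 10 is saponified selectively (LiOH, THF/H2O, 0 °C; the benzoate is slower) to 2-[2-{[4-(benzyloxy)-3,5-dimethoxyphenyl]methoxy}-3-methoxy-5-(methoxycarbonyl)phenyl]acetic acid F1.
- F1 is esterified with (2R)-2-hydroxy-1-(pyrrolidin-1-yl)propan-1-one (carbodiimide, DMAP) to the lactamide ester F2.
- Diazo transfer as in step 7 gives the diazo ester F3.
- Insertion with the matched enantiomer of Rh2(DOSP)4 (dirhodium tetrakis[N-(4-dodecylphenylsulfonyl)prolinate]) gives the dihydrobenzofuran lactamide ester F4. The auxiliary is taken as the mirror image of the one that favours the (2S,3S) series in closely related 7-alkoxy substrates.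
- NaOMe in MeOH then exchanges the auxiliary for methyl and equilibrates C3, giving 13.

**Step 16.** Activation and displacement may be slow because the phenol is flanked by two methoxy groups. During a slow reaction the product, an α-aryloxy ketone, can lose configuration at chain C2 by enolisation, or lose silanol by β-elimination. The fallback leaves the redox-condensation manifold. It sets out from 22 and returns at 23. The alcohol is converted with retention into (2S)-3-(tert-butyldimethylsilyloxy)-1-[3-methoxy-4-(triisopropylsilyloxy)phenyl]-1-oxopropan-2-yl methanesulfonate F5 (MsCl, Et3N, CH2Cl2, −20 °C). F5 is then displaced with inversion by the caesium phenoxide of 14 (Cs2CO3, MeCN, 0 °C), with a slight excess of 14 serving as buffer.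

**Step 17.** Chelation may be incomplete if the hindered aryloxy oxygen binds zinc poorly. An open Felkin-type transition state would then compete and bring in the threo isomer. The fallback replaces substrate control by catalyst control, from 23 to 24 with no new compound: transfer hydrogenation with RuCl(p-cymene)[(R,R)-TsDPEN] in HCO2H/Et3N. By the acetophenone model this catalyst should deliver the 1S alcohol, since here the alkyl chain outranks the aryl group in the priority rules.

**Step 6.** Transmetalation of the zinc enolate may be slow at the hindered ortho-alkoxy aryl–palladium centre. The aryl–palladium intermediate could then cyclise onto ring B by direct arylation or be reduced. The fallback builds the acetic acid side chain without cross-coupling. It sets out from 1 (and uses 6) and returns at 10.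
- 1 is O-allylated (allyl bromide, K2CO3) to methyl 3-methoxy-4-(prop-2-en-1-yloxy)benzoate F6.
- Aromatic Claisen rearrangement at about 200 °C gives methyl 4-hydroxy-3-methoxy-5-(prop-2-en-1-yl)benzoate F7.
- Alkylation with 6 gives methyl 4-{[4-(benzyloxy)-3,5-dimethoxyphenyl]methoxy}-3-methoxy-5-(prop-2-en-1-yl)benzoate F8.
- The alkene is cleaved (OsO4 cat., NaIO4, 2,6-lutidine) to methyl 4-{[4-(benzyloxy)-3,5-dimethoxyphenyl]methoxy}-3-methoxy-5-(2-oxoethyl)benzoate F9.
- Oxidation with NaClO2 gives the acid F1 described above, and MeI/K2CO3 gives 10.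

**Step 10.** Over-reduction is the concern: the O1–C2 bond is itself a benzylic aryl ether and may be hydrogenolysed once the benzyl group is gone, opening the ring. The fallback avoids hydrogen altogether, from 13 to 14 with no new compound: BCl3 with pentamethylbenzene as cation scavenger in CH2Cl2 at −78 °C removes the benzyl group as a benzyl cation equivalent.

## Further compounds

F1 | step 8 | 2-[2-{[4-(benzyloxy)-3,5-dimethoxyphenyl]methoxy}-3-methoxy-5-(methoxycarbonyl)phenyl]acetic acid | COC(=O)c1cc(CC(=O)O)c(OCc2cc(OC)c(OCc3ccccc3)c(OC)c2)c(OC)c1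
F2 | step 8 | methyl 4-{[4-(benzyloxy)-3,5-dimethoxyphenyl]methoxy}-3-methoxy-5-(2-oxo-2-{[(2R)-1-oxo-1-(pyrrolidin-1-yl)propan-2-yl]oxy}ethyl)benzoate | COC(=O)c1cc(CC(=O)O[C@H](C)C(=O)N2CCCC2)c(OCc2cc(OC)c(OCc3ccccc3)c(OC)c2)c(OC)c1
F3 | step 8 | (2R)-1-oxo-1-(pyrrolidin-1-yl)propan-2-yl 2-diazo-2-[2-{[4-(benzyloxy)-3,5-dimethoxyphenyl]methoxy}-3-methoxy-5-(methoxycarbonyl)phenyl]acetate | COC(=O)c1cc(C(=[N+]=[N-])C(=O)O[C@H](C)C(=O)N2CCCC2)c(OCc2cc(OC)c(OCc3ccccc3)c(OC)c2)c(OC)c1
F4 | step 8 | 5-methyl 3-[(2R)-1-oxo-1-(pyrrolidin-1-yl)propan-2-yl] (2R,3R)-2-[4-(benzyloxy)-3,5-dimethoxyphenyl]-7-methoxy-2,3-dihydro-1-benzofuran-3,5-dicarboxylate | COc1cc(cc(OC)c1OCc1ccccc1)[C@@H]1Oc2c(OC)cc(C(=O)OC)cc2[C@H]1C(=O)O[C@H](C)C(=O)N1CCCC1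
F5 | step 16 | (2S)-3-(tert-butyldimethylsilyloxy)-1-[3-methoxy-4-(triisopropylsilyloxy)phenyl]-1-oxopropan-2-yl methanesulfonate | COc1cc(ccc1O[Si](C(C)C)(C(C)C)C(C)C)C(=O)[C@@H](OS(C)(=O)=O)CO[Si](C)(C)C(C)(C)C
F0 | step 17 | none | none
F6 | step 6 | methyl 3-methoxy-4-(prop-2-en-1-yloxy)benzoate | COC(=O)c1ccc(OCC=C)c(OC)c1
F7 | step 6 | methyl 4-hydroxy-3-methoxy-5-(prop-2-en-1-yl)benzoate | COC(=O)c1cc(CC=C)c(O)c(OC)c1
F8 | step 6 | methyl 4-{[4-(benzyloxy)-3,5-dimethoxyphenyl]methoxy}-3-methoxy-5-(prop-2-en-1-yl)benzoate | COC(=O)c1cc(CC=C)c(OCc2cc(OC)c(OCc3ccccc3)c(OC)c2)c(OC)c1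
F9 | step 6 | methyl 4-{[4-(benzyloxy)-3,5-dimethoxyphenyl]methoxy}-3-methoxy-5-(2-oxoethyl)benzoate | COC(=O)c1cc(CC=O)c(OCc2cc(OC)c(OCc3ccccc3)c(OC)c2)c(OC)c1
F0 | step 10 | none | none
A1 | alternative 1 | (2R,3S)-3-[(tert-butyldimethylsilyloxy)methyl]-2-[3,5-dimethoxy-4-(methoxymethoxy)phenyl]-5-(1,3-dioxolan-2-yl)-2,3-dihydro-1-benzofuran-7-ol | COc1cc(cc(OC)c1OCOC)[C@@H]1Oc2c(O)cc(C3OCCO3)cc2[C@H]1CO[Si](C)(C)C(C)(C)C
A2 | alternative 1 | (1R,2S)-3-(tert-butyldimethylsilyloxy)-1-[3,5-dimethoxy-4-(methoxymethoxy)phenyl]-2-[5-(1,3-dioxolan-2-yl)-2-fluorophenyl]propan-1-ol | COc1cc(cc(OC)c1OCOC)[C@H](O)[C@H](CO[Si](C)(C)C(C)(C)C)c1cc(ccc1F)C1OCCO1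
A3 | alternative 2 | [(2R,3S)-5-formyl-2-(4-hydroxy-3,5-dimethoxyphenyl)-7-methoxy-2,3-dihydro-1-benzofuran-3-yl]methyl acetate | COc1cc(cc(OC)c1O)[C@@H]1Oc2c(OC)cc(C=O)cc2[C@H]1COC(C)=O
A4 | alternative 2 | (2S)-2-(5-formyl-2-hydroxy-3-methoxyphenyl)-3-(4-hydroxy-3,5-dimethoxyphenyl)propyl acetate | COc1cc(C[C@H](COC(C)=O)c2cc(C=O)cc(OC)c2O)cc(OC)c1O
A5 | alternative 3 | (2R,3S)-2-[4-({(1S,2R)-1-[4-(benzyloxy)-3-methoxyphenyl]-1,3-bis(tert-butyldimethylsilyloxy)propan-2-yl}oxy)-3,5-dimethoxyphenyl]-3-[(tert-butyldimethylsilyloxy)methyl]-7-methoxy-2,3-dihydro-1-benzofuran-5-carbaldehyde | COc1cc(ccc1OCc1ccccc1)[C@H](O[Si](C)(C)C(C)(C)C)[C@@H](CO[Si](C)(C)C(C)(C)C)Oc1c(OC)cc(cc1OC)[C@@H]1Oc2c(OC)cc(C=O)cc2[C@H]1CO[Si](C)(C)C(C)(C)C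
A6 | alternative 3 | 4-hydroxy-3-iodo-5-methoxybenzaldehyde | COc1cc(C=O)cc(I)c1O
A7 | alternative 3 | tert-butyl{[(2E)-3-[4-({(1S,2R)-1-[4-(benzyloxy)-3-methoxyphenyl]-1,3-bis(tert-butyldimethylsilyloxy)propan-2-yl}oxy)-3,5-dimethoxyphenyl]prop-2-en-1-yl]oxy}dimethylsilane | COc1cc(ccc1OCc1ccccc1)[C@H](O[Si](C)(C)C(C)(C)C)[C@@H](CO[Si](C)(C)C(C)(C)C)Oc1c(OC)cc(/C=C/CO[Si](C)(C)C(C)(C)C)cc1OC
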